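## Analysis of the target

The target, C30H26O10, is a 4→8-linked biflavanoid: an upper 7,4'-dihydroxyflavan (benzo ring A, pyran ring C, 4-hydroxyphenyl ring B, no oxygen at C3 or C5) whose C4 is bonded to C8 of a lower (+)-gallocatechin unit (benzo ring D, pyran ring F, pyrogallol ring E). Lower C2 (R) and C3 (S) are trans, exactly as in (+)-gallocatechin, whereas upper C2 (S) and C4 (R) hold ring B and ring D on opposite faces of ring C, the less stable 2,4-trans arrangement of a 2,4-diarylchroman. The two pairs of stereocentres are separated by the C4–C8 aryl bond, so the lower unit cannot be counted on to relay its configuration to upper C4. Seven phenols (one ring is an air-sensitive pyrogallol) and one secondary alcohol have to be carried; the benzylic C2–O1 bonds of both pyran rings can ionise under acid or be hydrogenolysed, and the doubly benzylic C4–C8 bond between two electron-rich rings is acid-labile. The difficulty is upper C4: it is a methine next to a CH2 group, with no C3 oxygen to steer the benzylic-cation coupling that serves for ordinary proanthocyanidins, so its absolute configuration and the trans relation to C2 must both come from reagent control. The strategy rests on the three carbon neighbours of upper C4 (C4a of ring A, C3, and C8 of ring D): seen from ring D it is the carbon of a formyl group on lower C8, ring A is a resorcinol that offers C4a and O1 on adjacent carbons, and C3–C2 is a two-carbon unit with C2 at the acetal oxidation level, that is, a vinyl ether.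

## Retrosynthetic reasoning

18 from 17. The last operation removes eight benzyl ethers from 17. Benzyl is chosen because the route passes through carbonate and hydride bases, an aryllithium, a Brønsted acid and a Lewis acid, and because one neutral hydrogenolysis then frees every hydroxyl without acid or base touching the C2–O1 and C4–C8 bonds.

17 from 12 and 15 (upper C2–ring B bond). Ring B is cut off at C2. In the forward direction the C2 acetal of 12 is ionised to the oxocarbenium ion 16, and the aryl group is delivered from the arylzinc chloride 15, itself made from bromide 13 through aryllithium 14. The cut is placed here because it makes ring B the incoming nucleophile: a nucleophile that approaches 16 along the axial trajectory, on the face away from the bulky C4 substituent, ends up trans to C4, which is what the target needs. Had ring B already been on C2 when that carbon became sp3 (by cycloaddition of an aryl-substituted alkene, or by hydride reduction of a 2-aryl ketal), the group entering last would be hydrogen and ring B would finish cis to C4.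

12 from 11. The 7-hydroxyl is capped as its benzyl ether. A free phenol would quench the organozinc reagent and, under the Lewis acid, open a para-quinone methide pathway. The new ether falls in the final hydrogenolysis at no extra cost.

11 from 6, 7 and 8 (C4–C4a, C3–C4 and O1–C2). This is the strategic disconnection. Ring C is taken apart into the formyl carbon of aldehyde 6 (C4), the C–C–O edge of resorcinol 7 (C4a, C8a, O1) and the two carbons of ethyl vinyl ether 8 (C3, C2). Forward, a chiral Brønsted acid has to bring about three events in one flask: hydroxyalkylation of 7 by 6 to the benzhydrol 9, dehydration of 9 to the ring-A o-quinone methide 10, and [4+2] capture of 10 by 8. The cut has four merits. Ring A and ring C come from two cheap achiral components, and only one stereocentre (C4) has to be set, at the moment C3–C4 forms. Compound 7 is symmetric, so the hydroxyalkylation has a single regiochemical outcome. Ring D of 6 has no free ortho hydroxyl, so the quinone methide can form only on ring A. C2 is left as an acetal, which is exactly what the next disconnection needs.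

6 from 4 through 5, and 4 from 3. The formyl group is traced to the aryllithium 5 and then to bromide 4. Lower C8 is the position of a benzylated flavan-3-ol that electrophilic bromination reaches first, and bromine–lithium exchange followed by formylation places the aldehyde carbon there without touching C6.

3 from 2 from 1. The six hydroxyls of (+)-gallocatechin 1 are benzylated in two stages, the phenols first under mild base (2) and then the C3 alcohol (3). Lower C2 and C3 are therefore taken from the chiral pool and never have to be made.

## Alternatives that were turned down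

Alternative 1: Lower ring F is disconnected at C3–C4 and O1–C2. In the forward key step a chiral phosphoric acid would turn the ring-D hydroxymethylphenol A2, which already carries the complete upper flavan, into its o-quinone methide, and the (E)-enol acetate A3 would add to it to give A1, the fully protected target with an acetate on lower C3. In its favour, the last union is convergent, ring F and both of its stereocentres arise in one step (against one stereocentre in the chosen key step), and the E geometry of A3 is carried suprafacially into the 2,3-trans relation. Against it, A2 presupposes that the upper flavan with its C4 and C2 stereocentres has already been built on a fully substituted, unsymmetrically protected ring D, so the hard problem of the target is postponed, not solved. The lower C2 and C3 centres, which 1 supplies for nothing, would have to be created by catalysis next to existing stereocentres. Flavan connectivity also requires the acetoxy-bearing carbon of A3 to bond to the quinone methide carbon; A3 must then react as a styrene polarised by ring E, whose para oxygen is twisted out of conjugation by its two neighbours, and against its enol-ester polarisation, which leads to the isoflavan connectivity. An acetate removal is added as well. By comparison, the chosen route needs no such regiochemical argument, because the oxygen of 8 sits on the carbon that must become C2, and it needs one catalytic stereocentre where this alternative needs four.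

Alternative 2: The same two bonds of ring C (C3–C4, O1–C2) are formed, but C4–C4a is made beforehand. In the forward key step the ring-A/ring-D benzhydrol A5 would be ionised by a chiral phosphoric acid to the ring-A o-quinone methide and trapped by the silyl enol ether A6 to give the 2-aryl-2-silyloxy ketal A4. In its favour, the two-component benzhydrol format is the best-precedented mode of chiral phosphoric acid o-quinone methide catalysis, no second phenol is present to compete, A6 is a stronger π-nucleophile than 8, and ring B arrives in the same step; on precedent and chemoselectivity of the cycloaddition this alternative is stronger than the chosen step. Against it, C2 of A4 is a ketal carbon, and the flavan is reached by delivering hydride to a 2-aryl oxocarbenium ion. The hydride takes the axial position away from the C4 substituent, so ring B ends equatorial and cis to C4, whereas the target is 2,4-trans. A5 also costs extra steps from 6 and is very acid-labile. By comparison, the chosen route forms the benzhydrol in the flask and leaves C2 as an aldehyde-level acetal, so that ring B enters as the nucleophile and ends trans; the benzhydrol format is kept in reserve as the fallback for the key step.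

Alternative 3: Ring C is disconnected at C2–C3 and O1–C2, with hydrogen added to C4. In the forward key step, asymmetric hydroformylation with Rh(acac)(CO)2 and a chiral bisphosphine under CO and H2 would convert the 1,1-diarylethene A8 into the lactol A7; the formyl group goes to the terminal carbon and the ring-A ortho hydroxyl closes the ring. In its favour, atom economy is complete, no cationic intermediate is involved, and A7 is at the same oxidation level as 12 and could enter the same endgame. Against it, C4 becomes stereogenic at the carbon that receives hydrogen, so the catalyst must distinguish the two faces of an alkene whose substituents are two aryl rings, both ortho-oxygenated and of similar size, and there is little structural basis for that discrimination. A8 is a twisted, tri-ortho-substituted alkene, so insertion should be slow and simple hydrogenation competes. A8 also needs about three extra steps from 6 (aryl addition, oxidation, methylenation). By comparison, in the chosen step the two rings play chemically different roles: ring A becomes the quinone methide bound to the catalyst and ring D is a spectator, which gives the catalyst a real handle and uses 6 directly.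

Key step: step 5

Assumption: the sense of induction of the phosphoric acid on this substrate cannot be predicted with certainty; the (R) acid is written, and its enantiomer is to be used if the (R) acid favours the C4 epimer. (R)-TRIP is (R)-3,3'-bis(2,4,6-triisopropylphenyl)-1,1'-binaphthyl-2,2'-diyl hydrogen phosphate. "Hexa-O-benzylgallocatechin-8-yl" means the (2R,3S)-3,5,7-tris(benzyloxy)-2-[3,4,5-tris(benzyloxy)phenyl]chroman-8-yl group.

## Route

Step 1
Reactants: 1 (+)-gallocatechin
Product: 2 5,7,3',4',5'-penta-O-benzyl-(+)-gallocatechin (C3 hydroxyl free)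
Conditions: BnBr (5.5 equiv), K2CO3, DMF (degassed, Ar), −10 °C → rt
Reagents that add atoms: benzyl bromide, BrCc1ccccc1
Why: Williamson etherification; carbonate deprotonates only the five phenols, so the C3 alcohol stays free, and exclusion of air and low temperature protect the pyrogallol ring from oxidation and C2 from base-induced epimerisation.

Step 2
Reactants: 2 penta-O-benzyl-(+)-gallocatechin
Product: 3 hexa-O-benzyl-(+)-gallocatechin
Conditions: NaH, BnBr, n-Bu4NI (cat.), DMF, 0 °C → rt
Reagents that add atoms: benzyl bromide, BrCc1ccccc1
Why: Williamson etherification of the secondary alkoxide; with every phenol already capped, the ring-opening pathway by which flavan-3-ols epimerise at C2 under base is closed, so both stereocentres are retained.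

Step 3
Reactants: 3 hexa-O-benzyl-(+)-gallocatechin
Product: 4 8-bromo-hexa-O-benzylgallocatechin
Conditions: NBS (1.0 equiv), CH2Cl2, −78 → 0 °C
Reagents that add atoms: N-bromosuccinimide, O=C1CCC(=O)N1Br
Why: Electrophilic aromatic bromination; ring D with three oxygen donors reacts far faster than ring E, and of its two free positions C8 (between O1 and one benzyloxy group) is the established and less hindered site in benzylated flavan-3-ols, C6 lying between two benzyloxy groups.

Step 4
Reactants: 4 8-bromo-hexa-O-benzylgallocatechin
Product: 6 hexa-O-benzylgallocatechin-8-carbaldehyde, via 8-lithio-hexa-O-benzylgallocatechin 5 (not isolated)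
Conditions: n-BuLi (1.1 equiv), THF, −78 °C; DMF, −78 → 0 °C; aq NH4Cl
Reagents that add atoms: N,N-dimethylformamide, CN(C)C=O
Why: Bromine–lithium exchange gives an aryllithium stabilised by its two flanking ether oxygens, and formylation with the formamide (Bouveault aldehyde synthesis) places the future upper C4 on lower C8; benzyl ethers and the lower stereocentres are inert at −78 °C.

Step 5
Reactants: 6 hexa-O-benzylgallocatechin-8-carbaldehyde; 7 resorcinol; 8 ethyl vinyl ether
Product: 11 (4R)-2-ethoxy-4-(hexa-O-benzylgallocatechin-8-yl)chroman-7-ol as C2 epimers, via benzhydrol 9 (not isolated), via ring-A o-quinone methide 10 (not isolated)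
Conditions: 7 (1.5 equiv), 8 (10 equiv), (R)-TRIP (10 mol %), 5 Å MS, CH2Cl2, 0 °C → rt, 6 added slowly by syringe pump; then PPTS (cat.), EtOH, rt
Reagents that add atoms: none
Why: The acid hydrogen-bonds to the formyl oxygen of 6 and to a hydroxyl of 7, so that C4 of 7 (para to one hydroxyl, ortho to the other; the two such positions are equivalent and the position between the hydroxyls is hindered) adds to the aldehyde in a Friedel–Crafts hydroxyalkylation and forms C4–C4a of benzhydrol 9. The carbinol carbon of 9 lies between a 2,4-dihydroxyphenyl and a 2,4,6-trioxygenated aryl ring and should ionise at once to the ring-A o-quinone methide 10, held by the chiral phosphate through a hydrogen bond or as an ion pair; ring D has no free ortho hydroxyl, so the quinone methide can form only on ring A. Vinyl ether 8 then adds in an inverse-electron-demand oxa-[4+2] cycloaddition (asynchronous, or stepwise through a β-aryl oxocarbenium ion that the phenolic oxygen captures), its unsubstituted carbon bonding to the benzylic carbon (C3–C4) and its oxygen-bearing carbon to the phenolic oxygen (O1–C2); ring C is the only ring closed, as a six-membered cyclic acetal by hetero-Diels–Alder closure. The closest known reaction types are the acid-catalysed three-component chroman synthesis from phenols, aldehydes and electron-rich alkenes and the chiral-phosphoric-acid-catalysed [4+2] cycloadditions of o-quinone methides released from o-hydroxybenzhydrols; combining the two in an enantioselective three-component format with a simple vinyl ether is an extension of both. C4 is set when C3–C4 forms: the phosphate bound at the quinone methide oxygen screens one face of the exocyclic double bond, and the remote lower C2 and C3 centres are not expected to override the catalyst; the carbinol centre of 9 is lost on dehydration and the acetal carbon C2 forms as a mixture, which is harmless because step 8 planarises it. The selectivity needed is capture of the cation by 8 in preference to a second molecule of 7, secured by the several-fold excess of 8 over 7 and by the slow addition, which keeps the concentration of 9 and 10 low. The sieves remove the equivalent of water that would otherwise hydrolyse 8, and the ethanolic PPTS treatment returns any phenol parked as a 1-ethoxyethyl ether without changing the ethyl acetal at C2.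

Step 6
Reactants: 11 (4R)-2-ethoxy-4-(hexa-O-benzylgallocatechin-8-yl)chroman-7-ol
Product: 12 (4R)-7-(benzyloxy)-2-ethoxy-4-(hexa-O-benzylgallocatechin-8-yl)chromane as C2 epimers
Conditions: BnBr, K2CO3, DMF, rt
Reagents that add atoms: benzyl bromide, BrCc1ccccc1
Why: Williamson etherification of the only free phenol; the basic medium leaves the acid-labile C2 acetal and the C4 stereocentre untouched.

Step 7
Reactants: 13 1-(benzyloxy)-4-bromobenzene
Product: 15 [4-(benzyloxy)phenyl]zinc chloride as a solution for step 8, via 4-(benzyloxy)phenyllithium 14 (not isolated)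
Conditions: n-BuLi (1.0 equiv), Et2O, −78 → 0 °C; ZnCl2 (1.0 equiv, Et2O), 0 °C → rt; diluted with PhMe
Reagents that add atoms: ZnCl2 (zinc dichloride), Cl[Zn]Cl
Why: Bromine–lithium exchange followed by transmetalation of the aryllithium onto one equivalent of ZnCl2 gives the monoarylzinc chloride (as its LiCl adduct), so that each molecule of 13 supplies one transferable aryl group; arylzinc halides are the classical carbon nucleophiles for α-halo ethers and oxocarbenium ions, tolerate a Lewis acid and benzyl ethers, and ether/toluene avoids strongly coordinating solvent in step 8.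

Step 8
Reactants: 12 (4R)-7-(benzyloxy)-2-ethoxy-4-(hexa-O-benzylgallocatechin-8-yl)chromane; 15 [4-(benzyloxy)phenyl]zinc chloride
Product: 17 (2S,4R)-7-(benzyloxy)-2-[4-(benzyloxy)phenyl]-4-(hexa-O-benzylgallocatechin-8-yl)chromane (octa-O-benzyl target), via C2 oxocarbenium ion 16 (not isolated)
Conditions: 15 (2.0 equiv), BF3·OEt2 (2.0 equiv, added last), CH2Cl2/PhMe/Et2O, −78 → −40 °C; aq NH4Cl at −40 °C
Reagents that add atoms: none
Why: Lewis-acid-mediated substitution of a cyclic O,O-acetal by an arylzinc nucleophile, a reaction type known for 2-alkoxy and 2-acyloxy tetrahydropyrans, α-halo ethers and glycosyl donors: BF3 removes ethoxide from either C2 epimer to give the same oxocarbenium ion 16, and the electron-rich aryl group adds along the axial trajectory on the face opposite the bulky C4 substituent, which sets C2 (S) trans to C4. The low temperature and cold quench are meant to prevent re-ionisation of the new benzylic C2–O1 bond towards the more stable cis isomer.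

Step 9
Reactants: 17 octa-O-benzyl target
Product: 18 (2R,3S)-8-[(2S,4R)-7-hydroxy-2-(4-hydroxyphenyl)chroman-4-yl]-2-(3,4,5-trihydroxyphenyl)chromane-3,5,7-triol (target)
Conditions: H2 (1 atm), Pd(OH)2/C, THF/MeOH, rt; filtration and concentration under Ar
Reagents that add atoms: none
Why: Catalytic hydrogenolysis of the eight benzyl ethers; exocyclic O–benzyl bonds are cleaved more readily than the cyclic benzylic C2–O1 bonds of rings C and F, as is established for benzylated flavan-3-ols and their 4→8 dimers, and the neutral conditions leave all four stereocentres and the C4–C8 bond alone.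

## Compound list

1 | (+)-gallocatechin, (2R,3S)-2-(3,4,5-trihydroxyphenyl)chromane-3,5,7-triol | Oc1cc(O)c2c(c1)O[C@H](c1cc(O)c(O)c(O)c1)[C@@H](O)C2 | starting material
2 | (2R,3S)-5,7-bis(benzyloxy)-2-[3,4,5-tris(benzyloxy)phenyl]chroman-3-ol (penta-O-benzylgallocatechin) | C(c5ccccc5)Oc1cc(OCc5ccccc5)c2c(c1)O[C@H](c1cc(OCc5ccccc5)c(OCc5ccccc5)c(OCc5ccccc5)c1)[C@@H](O)C2 | intermediate
3 | (2R,3S)-3,5,7-tris(benzyloxy)-2-[3,4,5-tris(benzyloxy)phenyl]chromane (hexa-O-benzylgallocatechin) | C(c5ccccc5)Oc1cc(OCc5ccccc5)c2c(c1)O[C@H](c1cc(OCc5ccccc5)c(OCc5ccccc5)c(OCc5ccccc5)c1)[C@@H](OCc5ccccc5)C2 | intermediate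
4 | (2R,3S)-8-bromo-3,5,7-tris(benzyloxy)-2-[3,4,5-tris(benzyloxy)phenyl]chromane | Brc3c(OCc5ccccc5)cc(OCc5ccccc5)c4c3O[C@H](c3cc(OCc5ccccc5)c(OCc5ccccc5)c(OCc5ccccc5)c3)[C@@H](OCc5ccccc5)C4 | intermediate
5 | (2R,3S)-hexa-O-benzylgallocatechin-8-yllithium | [Li]c3c(OCc5ccccc5)cc(OCc5ccccc5)c4c3O[C@H](c3cc(OCc5ccccc5)c(OCc5ccccc5)c(OCc5ccccc5)c3)[C@@H](OCc5ccccc5)C4 | intermediate
6 | (2R,3S)-3,5,7-tris(benzyloxy)-2-[3,4,5-tris(benzyloxy)phenyl]chromane-8-carbaldehyde | O=Cc3c(OCc5ccccc5)cc(OCc5ccccc5)c4c3O[C@H](c3cc(OCc5ccccc5)c(OCc5ccccc5)c(OCc5ccccc5)c3)[C@@H](OCc5ccccc5)C4 | intermediate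
7 | resorcinol (benzene-1,3-diol) | Oc1cccc(O)c1 | starting material
8 | ethyl vinyl ether | C=COCC | starting material
9 | (2,4-dihydroxyphenyl)(hexa-O-benzylgallocatechin-8-yl)methanol, carbinol epimers | OC(c1ccc(O)cc1O)c3c(OCc5ccccc5)cc(OCc5ccccc5)c4c3O[C@H](c3cc(OCc5ccccc5)c(OCc5ccccc5)c(OCc5ccccc5)c3)[C@@H](OCc5ccccc5)C4 | intermediate
10 | 6-[(hexa-O-benzylgallocatechin-8-yl)methylidene]-3-hydroxycyclohexa-2,4-dien-1-one (ring-A o-quinone methide; alkene geometry not fixed, E expected) | O=C1C=C(O)C=CC1=Cc3c(OCc5ccccc5)cc(OCc5ccccc5)c4c3O[C@H](c3cc(OCc5ccccc5)c(OCc5ccccc5)c(OCc5ccccc5)c3)[C@@H](OCc5ccccc5)C4 | intermediate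
11 | (4R)-2-ethoxy-4-[(2R,3S)-hexa-O-benzylgallocatechin-8-yl]chroman-7-ol, C2 epimers | CCOC2C[C@@H](c3c(OCc5ccccc5)cc(OCc5ccccc5)c4c3O[C@H](c3cc(OCc5ccccc5)c(OCc5ccccc5)c(OCc5ccccc5)c3)[C@@H](OCc5ccccc5)C4)c3ccc(O)cc3O2 | intermediate
12 | (4R)-7-(benzyloxy)-2-ethoxy-4-[(2R,3S)-hexa-O-benzylgallocatechin-8-yl]chromane, C2 epimers | CCOC2C[C@@H](c3c(OCc5ccccc5)cc(OCc5ccccc5)c4c3O[C@H](c3cc(OCc5ccccc5)c(OCc5ccccc5)c(OCc5ccccc5)c3)[C@@H](OCc5ccccc5)C4)c3ccc(OCc5ccccc5)cc3O2 | intermediate
13 | 1-(benzyloxy)-4-bromobenzene | Brc1ccc(OCc2ccccc2)cc1 | starting material
14 | 4-(benzyloxy)phenyllithium | [Li]c1ccc(OCc2ccccc2)cc1 | intermediate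
15 | [4-(benzyloxy)phenyl]zinc chloride | Cl[Zn]c1ccc(OCc2ccccc2)cc1 | intermediate
16 | (4R)-7-(benzyloxy)-4-[(2R,3S)-hexa-O-benzylgallocatechin-8-yl]-3,4-dihydrochromenylium ethoxytrifluoroborate (C2 oxocarbenium ion) | C=2C[C@@H](c3c(OCc5ccccc5)cc(OCc5ccccc5)c4c3O[C@H](c3cc(OCc5ccccc5)c(OCc5ccccc5)c(OCc5ccccc5)c3)[C@@H](OCc5ccccc5)C4)c3ccc(OCc5ccccc5)cc3[O+]=2.CCO[B-](F)(F)F | intermediate
17 | (2S,4R)-7-(benzyloxy)-2-[4-(benzyloxy)phenyl]-4-[(2R,3S)-hexa-O-benzylgallocatechin-8-yl]chromane (octa-O-benzyl target) | O(Cc5ccccc5)c1ccc([C@@H]2C[C@@H](c3c(OCc5ccccc5)cc(OCc5ccccc5)c4c3O[C@H](c3cc(OCc5ccccc5)c(OCc5ccccc5)c(OCc5ccccc5)c3)[C@@H](OCc5ccccc5)C4)c3ccc(OCc5ccccc5)cc3O2)cc1 | intermediate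
18 | (2R,3S)-8-[(2S,4R)-7-hydroxy-2-(4-hydroxyphenyl)chroman-4-yl]-2-(3,4,5-trihydroxyphenyl)chromane-3,5,7-triol | Oc1ccc([C@@H]2C[C@@H](c3c(O)cc(O)c4c3O[C@H](c3cc(O)c(O)c(O)c3)[C@@H](O)C4)c3ccc(O)cc3O2)cc1 | target

## Step count and least certain steps

Total: 9 steps. Longest linear sequence: 8 steps (steps 1–6, 8 and 9, from 1). Step 7 is a one-step side branch from 13.

**Step 5 (key step).** Three processes are most likely to fail it. The first is double arylation of the aldehyde carbon: a second resorcinol, or ring A of the product, may capture the cation derived from 9 and 10, because phenols hydrogen-bonded to the phosphate are delivered inside the ion pair whereas the vinyl ether has no such handle. The second is poor facial selectivity at C4, for the same reason, made worse by the free para hydroxyl, which lets the cation be held as a para-quinone methide far from the reacting carbon. The third is slow hydroxyalkylation, since the formyl group of 6 is flanked by two ortho oxygens and deactivated by three donors, while 8 is meanwhile consumed by hydrolysis or by acetalisation of phenols.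

The fallback sets out from 6 and returns to the route at 12, so that step 6 is no longer needed. Commercial 5-(benzyloxy)-2-bromophenol is treated with n-BuLi (2.2 equiv, THF, −78 → 0 °C) to give the ortho-lithiated phenoxide, lithium 5-(benzyloxy)-2-lithiophenolate F1. This adds to 6 at −78 °C and should give the o-hydroxybenzhydrol (4-benzyloxy-2-hydroxyphenyl)(hexa-O-benzylgallocatechin-8-yl)methanol F2 as carbinol epimers, used crude. F2 and 8 are then combined with (R)-TRIP in CH2Cl2 over 5 Å MS. This is the two-component benzhydrol format for which chiral-phosphoric-acid o-quinone methide cycloadditions are established; no second phenol and no para hydroxyl are present, and 12 should form directly. Because the lower unit is enantiopure, the C4 epimers are diastereomers and can be separated by chromatography if catalyst control is incomplete.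

**Step 8.** Four processes are most likely to fail it. Aryl transfer from the monoarylzinc chloride may be slow, so that the oxocarbenium ion is lost by elimination of the C3 proton to the 4H-chromene. Ionisation may occur in the wrong sense: loss of the phenolic O1 in place of ethoxide opens the ring, and arylation of the acyclic oxocarbenium ion followed by reclosure would not be stereocontrolled. The trans relation may erode by reversible heterolysis of the new C2–O1 bond, which is benzylic to a para-alkoxyphenyl ring, towards the more stable cis isomer. Aryl transfer from zinc to boron may divert part of the nucleophile.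

The fallback sets out from 12 and returns at 17. Acetal 12 is hydrolysed (AcOH/H2O/THF, 40 °C) to the lactol (4R)-7-(benzyloxy)-4-(hexa-O-benzylgallocatechin-8-yl)chroman-2-ol F3. The Grignard reagent 4-(benzyloxy)phenylmagnesium bromide F4, made from 13 and Mg turnings in THF, is added in excess (3 equiv, 0 °C) and reacts with the hydroxy-aldehyde form of F3 to give the diol 1-[4-(benzyloxy)phenyl]-3-[4-(benzyloxy)-2-hydroxyphenyl]-3-(hexa-O-benzylgallocatechin-8-yl)propan-1-ol F5 as carbinol epimers. MnO2 (CH2Cl2, rt) oxidises the activated benzylic alcohol to the ketone 1-[4-(benzyloxy)phenyl]-3-[4-(benzyloxy)-2-hydroxyphenyl]-3-(hexa-O-benzylgallocatechin-8-yl)propan-1-one F6. Noyori transfer hydrogenation with RuCl[(R,R)-TsDPEN](p-cymene) and HCO2H/Et3N should set the carbinol by catalyst control and give the (1R,3R)-configured alcohol F7. Mitsunobu cyclisation (PPh3, DIAD, THF, 0 °C) then closes O1–C2 with inversion, which gives the (2S) centre trans to C4 in 17.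

**Step 9.** The likely failures are over-reduction (hydrogenolysis of the benzylic C2–O1 bonds of rings C and F, which opens the pyran rings), stalling at partially benzylated material because the substrate is hindered and poorly soluble, and air oxidation of the pyrogallol ring during isolation. The fallback sets out from 17 and returns at 18. The benzyl ethers are removed by Lewis-acid dealkylation with BCl3 and pentamethylbenzene as cation scavenger (CH2Cl2, −78 °C, methanol quench at low temperature), which involves no hydrogen and no metal surface. This fallback makes no compound outside the list.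

**Step 4 (and the bromination before it).** The likely failures are protonation of 5 by adventitious acid or its alkylation by the 1-bromobutane formed in the exchange, metalation of a benzyl ether in competition with the exchange, and incomplete C8 selectivity in step 3 carried through. The fallback sets out from 3 and returns at 6. Vilsmeier–Haack formylation (POCl3, DMF, 0 °C → 50 °C, then aq NaOAc) places the formyl group on ring D by electrophilic substitution without any organolithium, and the C8 aldehyde is separated from any C6 isomer by chromatography. This fallback makes no compound outside the list.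

## Further compounds

F1 | step 5 | lithium 5-(benzyloxy)-2-lithiophenolate | [Li]Oc1cc(OCc2ccccc2)ccc1[Li]
F2 | step 5 | (4-benzyloxy-2-hydroxyphenyl)(hexa-O-benzylgallocatechin-8-yl)methanol, carbinol epimers | OC(c1ccc(OCc5ccccc5)cc1O)c3c(OCc5ccccc5)cc(OCc5ccccc5)c4c3O[C@H](c3cc(OCc5ccccc5)c(OCc5ccccc5)c(OCc5ccccc5)c3)[C@@H](OCc5ccccc5)C4
F3 | step 8 | (4R)-7-(benzyloxy)-4-(hexa-O-benzylgallocatechin-8-yl)chroman-2-ol, lactol epimers | OC2C[C@@H](c3c(OCc5ccccc5)cc(OCc5ccccc5)c4c3O[C@H](c3cc(OCc5ccccc5)c(OCc5ccccc5)c(OCc5ccccc5)c3)[C@@H](OCc5ccccc5)C4)c3ccc(OCc5ccccc5)cc3O2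
F4 | step 8 | 4-(benzyloxy)phenylmagnesium bromide | Br[Mg]c1ccc(OCc2ccccc2)cc1
F5 | step 8 | (3R)-1-[4-(benzyloxy)phenyl]-3-[4-(benzyloxy)-2-hydroxyphenyl]-3-(hexa-O-benzylgallocatechin-8-yl)propan-1-ol, carbinol epimers | OC(c1ccc(OCc5ccccc5)cc1)C[C@@H](c3c(OCc5ccccc5)cc(OCc5ccccc5)c4c3O[C@H](c3cc(OCc5ccccc5)c(OCc5ccccc5)c(OCc5ccccc5)c3)[C@@H](OCc5ccccc5)C4)c3ccc(OCc5ccccc5)cc3O
F6 | step 8 | (3R)-1-[4-(benzyloxy)phenyl]-3-[4-(benzyloxy)-2-hydroxyphenyl]-3-(hexa-O-benzylgallocatechin-8-yl)propan-1-one | O=C(c1ccc(OCc5ccccc5)cc1)C[C@@H](c3c(OCc5ccccc5)cc(OCc5ccccc5)c4c3O[C@H](c3cc(OCc5ccccc5)c(OCc5ccccc5)c(OCc5ccccc5)c3)[C@@H](OCc5ccccc5)C4)c3ccc(OCc5ccccc5)cc3O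
F7 | step 8 | (1R,3R)-1-[4-(benzyloxy)phenyl]-3-[4-(benzyloxy)-2-hydroxyphenyl]-3-(hexa-O-benzylgallocatechin-8-yl)propan-1-ol | O[C@@H](c1ccc(OCc5ccccc5)cc1)C[C@@H](c3c(OCc5ccccc5)cc(OCc5ccccc5)c4c3O[C@H](c3cc(OCc5ccccc5)c(OCc5ccccc5)c(OCc5ccccc5)c3)[C@@H](OCc5ccccc5)C4)c3ccc(OCc5ccccc5)cc3O
F0 | step 9 | none | none
F0 | step 4 | none | none
A1 | alternative 1 | hepta-O-benzyl target with an acetate on lower C3 | O(Cc5ccccc5)c1ccc([C@@H]2C[C@@H](c3c(OCc5ccccc5)cc(OCc5ccccc5)c4c3O[C@H](c3cc(OCc5ccccc5)c(OCc5ccccc5)c(OCc5ccccc5)c3)[C@@H](OC(C)=O)C4)c3ccc(OCc5ccccc5)cc3O2)cc1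
A2 | alternative 1 | 2-[(2S,4R)-7-(benzyloxy)-2-(4-benzyloxyphenyl)chroman-4-yl]-3,5-bis(benzyloxy)-6-(hydroxymethyl)phenol | O(Cc5ccccc5)c1ccc([C@@H]2C[C@@H](c3c(OCc5ccccc5)cc(OCc5ccccc5)c(CO)c3O)c3ccc(OCc5ccccc5)cc3O2)cc1
A3 | alternative 1 | (E)-2-[3,4,5-tris(benzyloxy)phenyl]vinyl acetate | CC(=O)O/C=C/c1cc(OCc2ccccc2)c(OCc2ccccc2)c(OCc2ccccc2)c1
A4 | alternative 2 | (4R)-7-(benzyloxy)-2-[4-(benzyloxy)phenyl]-2-(tert-butyldimethylsilyloxy)-4-(hexa-O-benzylgallocatechin-8-yl)chromane, C2 epimers | CC(C)(C)[Si](C)(C)OC2(c1ccc(OCc5ccccc5)cc1)C[C@@H](c3c(OCc5ccccc5)cc(OCc5ccccc5)c4c3O[C@H](c3cc(OCc5ccccc5)c(OCc5ccccc5)c(OCc5ccccc5)c3)[C@@H](OCc5ccccc5)C4)c3ccc(OCc5ccccc5)cc3O2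
A5 | alternative 2 | (4-benzyloxy-2-hydroxyphenyl)(hexa-O-benzylgallocatechin-8-yl)methanol, carbinol epimers | OC(c1ccc(OCc5ccccc5)cc1O)c3c(OCc5ccccc5)cc(OCc5ccccc5)c4c3O[C@H](c3cc(OCc5ccccc5)c(OCc5ccccc5)c(OCc5ccccc5)c3)[C@@H](OCc5ccccc5)C4
A6 | alternative 2 | {[1-(4-benzyloxyphenyl)ethenyl]oxy}(tert-butyl)dimethylsilane | C=C(O[Si](C)(C)C(C)(C)C)c1ccc(OCc2ccccc2)cc1
A7 | alternative 3 | (4R)-7-(benzyloxy)-4-(hexa-O-benzylgallocatechin-8-yl)chroman-2-ol, lactol epimers | OC2C[C@@H](c3c(OCc5ccccc5)cc(OCc5ccccc5)c4c3O[C@H](c3cc(OCc5ccccc5)c(OCc5ccccc5)c(OCc5ccccc5)c3)[C@@H](OCc5ccccc5)C4)c3ccc(OCc5ccccc5)cc3O2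
A8 | alternative 3 | 5-(benzyloxy)-2-[1-(hexa-O-benzylgallocatechin-8-yl)ethenyl]phenol | C=C(c1ccc(OCc5ccccc5)cc1O)c3c(OCc5ccccc5)cc(OCc5ccccc5)c4c3O[C@H](c3cc(OCc5ccccc5)c(OCc5ccccc5)c(OCc5ccccc5)c3)[C@@H](OCc5ccccc5)C4
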